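**Retrosynthetic overview**
1. Target ⇐ MOM removal ⇐ ArBr → ArCHO ⇐ 19 ⇐ OH-directed hydrogenation (sets C-9) ⇐ 18 ⇐ MeCeCl2 addition (sets C-8) ⇐ enone 17.
2. Key disconnection C-9–C-11: intermolecular aldol (then dehydration) between the regiodefined C-8/C-9 lithium enolate 14 of the cis-decalone and aryl aldehyde 4.
3. Enolate 14 ⇐ Li/NH3 opening of cyclopropyl ketone 13, used in the same flask ⇐ OH-directed cyclopropanation of allylic alcohol 11 (sets the cis ring fusion and the angular CH3) ⇐ lipase resolution of Luche alcohol 10 ⇐ Birch enone 9 ⇐ 6-methoxy-1-tetralone 5.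
4. Aldehyde 4 ⇐ directed ortho-lithiation/formylation of bis-MOM bromohydroquinone 2.
5. Ring order: ring A is the saturated ring of the tetralone, ring B comes from its anisole ring (Birch), the hydroquinone ring is bought; no ring is built de novo.

Assumption: the SMILES is read literally, i.e. a cis-fused decalin (H-5 and CH3-10 on the same, β, face; 8α-OH, 9β-CH2Ar); drimane locants are used in the comments (carbinol carbon = C-8, benzylic CH2 = C-11).

**Route**

Step 1
Reactants: 1 2-bromobenzene-1,4-diol
Product: 2 2-bromo-1,4-bis(methoxymethoxy)benzene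
Conditions: MOMCl, i-Pr2NEt, CH2Cl2, 0 °C → rt
Reagents that add atoms: chloromethyl methyl ether, COCCl
Why: O-alkylation of both phenols gives acetal ethers that withstand the later organolithium steps and act as ortho-directing groups; no stereocenter.

Step 2
Reactants: 2 2-bromo-1,4-bis(methoxymethoxy)benzene
Product: 4 2-bromo-3,6-bis(methoxymethoxy)benzaldehyde, via aryllithium 3 (not isolated)
Conditions: LiN(i-Pr)2, THF, −78 °C; DMF; H2O
Reagents that add atoms: N,N-dimethylformamide, CN(C)C=O
Why: Directed ortho-metalation removes the most acidic ring proton (flanked by Br and OMOM) at −78 °C, below the benzyne threshold, and DMF formylates the aryllithium; no stereocenter.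

Step 3
Reactants: 5 6-methoxy-1-tetralone
Product: 6 6-methoxy-1,1-dimethyl-1,2,3,4-tetrahydronaphthalene
Conditions: Me2TiCl2 (from TiCl4 + Me2Zn), CH2Cl2, −30 °C → rt
Reagents that add atoms: dimethyltitanium dichloride, C[Ti](C)(Cl)Cl (prepared in the flask from dimethylzinc, C[Zn]C)
Why: Reetz geminal dimethylation replaces the aryl ketone oxygen by two methyl groups through a benzylic cation stabilised by the para methoxy group; no stereocenter.

Step 4
Reactants: 6 6-methoxy-1,1-dimethyl-1,2,3,4-tetrahydronaphthalene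
Product: 7 6-methoxy-1,1-dimethyl-1,2,3,4,5,8-hexahydronaphthalene
Conditions: Li, NH3(l), t-BuOH, THF, −78 → −33 °C; then MeOH, H2O
Reagents that add atoms: none
Why: Birch reduction of the anisole ring leaves the methoxy- and alkyl-bearing carbons unsaturated and gives the 1,4-dihydro enol ether; no stereocenter.

Step 5
Reactants: 7 6-methoxy-1,1-dimethyl-1,2,3,4,5,8-hexahydronaphthalene
Product: 9 rac-5,5-dimethyl-4,4a,5,6,7,8-hexahydronaphthalen-2(3H)-one, via β,γ-enone 8 (not isolated)
Conditions: 2 M HCl (aq), THF–MeOH, 50 °C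
Reagents that add atoms: water, O
Why: Enol ether hydrolysis followed by acid-catalysed migration of the β,γ double bond into conjugation gives the enone; C-4a (future C-5) is formed racemic here.

Step 6
Reactants: 9 rac-5,5-dimethyl-4,4a,5,6,7,8-hexahydronaphthalen-2(3H)-one
Product: 10 rac-(2S*,4aR*)-5,5-dimethyl-2,3,4,4a,5,6,7,8-octahydronaphthalen-2-ol
Conditions: NaBH4, CeCl3·7H2O, MeOH, −78 °C; silica chromatography
Reagents that add atoms: none
Why: Luche 1,2-reduction delivers hydride pseudo-axially on the face opposite H-4a, so the pseudo-equatorial alcohol cis to H-4a predominates (minor trans isomer removed on silica); still racemic.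

Step 7
Reactants: 10 rac-(2S*,4aR*)-5,5-dimethyl-2,3,4,4a,5,6,7,8-octahydronaphthalen-2-ol
Product: 11 (2S,4aR)-5,5-dimethyl-2,3,4,4a,5,6,7,8-octahydronaphthalen-2-ol
Conditions: lipase PS (Burkholderia cepacia, immobilised), vinyl acetate, t-BuOMe, 30 °C, stopped at ca. 55% conversion; silica chromatography
Reagents that add atoms: none
Why: Enzymatic kinetic resolution by transesterification: following Kazlauskas' rule the lipase acetylates the (2R) enantiomer, so running past half conversion leaves the (2S,4aR) alcohol in high ee and fixes the absolute configuration of the route.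

Step 8
Reactants: 11 (2S,4aR)-5,5-dimethyl-2,3,4,4a,5,6,7,8-octahydronaphthalen-2-ol
Product: 12 (2S,4aR)-5,5-dimethyldecahydro-1,8a-methanonaphthalen-2-ol (CH2 bridge between C-1 and C-8a on the face of OH and H-4a)
Conditions: Et2Zn, CH2I2, CH2Cl2, 0 °C → rt
Reagents that add atoms: diiodomethane, ICI
Why: Hydroxyl-directed Simmons–Smith (Furukawa) cyclopropanation delivers the zinc carbenoid to the alkene face that carries OH, which is the face of H-4a, so the new CH2 (the future angular CH3) is set cis to the ring-fusion hydrogen.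

Step 9
Reactants: 12 cyclopropyl carbinol
Product: 13 (4aR)-5,5-dimethyloctahydro-1,8a-methanonaphthalen-2(1H)-one (CH2 bridge cis to H-4a)
Conditions: (n-Pr4N)RuO4 (5 mol %), N-methylmorpholine N-oxide, 4 Å MS, CH2Cl2, rt
Reagents that add atoms: none
Why: Ley–Griffith oxidation converts the carbinol into the conjugated cyclopropyl ketone under neutral conditions without touching the three-membered ring; no stereocenter changes.

Step 10
Reactants: 13 cyclopropyl ketone; 4 2-bromo-3,6-bis(methoxymethoxy)benzaldehyde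
Product: 15 (1S,4aR,8aS)-1-{[2-bromo-3,6-bis(methoxymethoxy)phenyl](hydroxy)methyl}-5,5,8a-trimethyloctahydronaphthalen-2(1H)-one (both carbinol epimers), via lithium enolate 14 (not isolated)
Conditions: Li (2.0 equiv), t-BuOH (1.0 equiv), NH3(l)–THF, −78 °C; NH3 evaporated, THF; 4 in THF, −78 °C; AcOH, −78 °C
Reagents that add atoms: none
Why: Dissolving-metal reductive opening cleaves the external C-9–CH2 cyclopropane bond that overlaps the carbonyl π system, unmasking the angular methyl with the cis fusion intact and leaving the regiodefined C-8/C-9 lithium enolate, which after removal of NH3 undergoes an intermolecular aldol addition through a closed Zimmerman–Traxler transition state to the non-enolisable aryl aldehyde and forms the C-9–C-11 bond that joins the two fragments (the new centres at C-9 and C-11 are removed in the next step).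

Step 11
Reactants: 15 aldol adduct
Product: 17 (1Z,4aR,8aS)-1-[2-bromo-3,6-bis(methoxymethoxy)benzylidene]-5,5,8a-trimethyloctahydronaphthalen-2(1H)-one, via mesylate 16 (not isolated)
Conditions: MsCl, Et3N, CH2Cl2, 0 °C; then DBU, rt
Reagents that add atoms: none
Why: Aldol dehydration through the electron-rich benzylic mesylate (E1cB/E1) gives the exocyclic enone, expected mainly as the Z isomer with the aryl group turned away from quaternary C-10; the geometry has no consequence later.

Step 12
Reactants: 17 benzylidene enone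
Product: 18 (1Z,2R,4aR,8aS)-1-[2-bromo-3,6-bis(methoxymethoxy)benzylidene]-2,5,5,8a-tetramethyldecahydronaphthalen-2-ol
Conditions: MeLi, CeCl3 (anhydrous), THF, −78 °C; H2O
Reagents that add atoms: methyllithium, [Li]C
Why: Organocerium 1,2-addition to a hindered, enolisable enone: with C-9 trigonal, the α face of C-8 is screened by the axial C-1 methylene of ring A, so methyl enters from the β (equatorial) side and gives the 8α-OH/8β-CH3 carbinol.

Step 13
Reactants: 18 allylic alcohol
Product: 19 (1R,2R,4aR,8aS)-1-[2-bromo-3,6-bis(methoxymethoxy)benzyl]-2,5,5,8a-tetramethyldecahydronaphthalen-2-ol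
Conditions: [Ir(cod)(PCy3)(py)]PF6 (10 mol %), H2 (1 atm), CH2Cl2, rt
Reagents that add atoms: none
Why: Hydroxyl-directed homogeneous hydrogenation: the cationic iridium catalyst binds the tertiary allylic OH and delivers H2 to the same (α) face of the exocyclic alkene, placing H-9 cis to OH and the benzyl group β as in the target.

Step 14
Reactants: 19 aryl bromide
Product: 21 2-{[(1R,2R,4aR,8aS)-2-hydroxy-2,5,5,8a-tetramethyldecahydronaphthalen-1-yl]methyl}-3,6-bis(methoxymethoxy)benzaldehyde, via dilithio species 20 (not isolated)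
Conditions: t-BuLi (3.2 equiv), THF, −78 °C; DMF; H2O
Reagents that add atoms: N,N-dimethylformamide, CN(C)C=O
Why: After deprotonation of the alcohol, bromine–lithium exchange gives an aryllithium stabilised by the neighbouring OMOM group, which DMF formylates; no stereocenter is touched.

Step 15
Reactants: 21 bis-MOM aldehyde
Product: 22 3,6-dihydroxy-2-{[(1R,2R,4aR,8aS)-2-hydroxy-2,5,5,8a-tetramethyldecahydronaphthalen-1-yl]methyl}benzaldehyde
Conditions: HCl (1 M in MeOH), 0 °C → rt, N2
Reagents that add atoms: none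
Why: Acid-catalysed acetal exchange removes both MOM ethers under conditions intended to be too mild to ionise the tertiary alcohol, releasing the hydroquinone aldehyde; no stereocenter is touched.

**Compound list**
1 | 2-bromobenzene-1,4-diol (bromohydroquinone) | Oc1ccc(O)c(Br)c1 | starting material
2 | 2-bromo-1,4-bis(methoxymethoxy)benzene | COCOc1ccc(OCOC)c(Br)c1 | intermediate
3 | [2-bromo-3,6-bis(methoxymethoxy)phenyl]lithium (in situ) | COCOc1ccc(OCOC)c([Li])c1Br | intermediate
4 | 2-bromo-3,6-bis(methoxymethoxy)benzaldehyde | O=Cc1c(Br)c(OCOC)ccc1OCOC | intermediate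
5 | 6-methoxy-3,4-dihydronaphthalen-1(2H)-one (6-methoxy-1-tetralone) | COc1ccc2c(c1)CCCC2=O | starting material
6 | 6-methoxy-1,1-dimethyl-1,2,3,4-tetrahydronaphthalene | COc1ccc2c(c1)CCCC2(C)C | intermediate
7 | 6-methoxy-1,1-dimethyl-1,2,3,4,5,8-hexahydronaphthalene | COC1=CCC2=C(C1)CCCC2(C)C | intermediate
8 | 5,5-dimethyl-3,4,5,6,7,8-hexahydronaphthalen-2(1H)-one (in situ) | O=C1CCC2=C(C1)CCCC2(C)C | intermediate
9 | rac-5,5-dimethyl-4,4a,5,6,7,8-hexahydronaphthalen-2(3H)-one | O=C1C=C2CCCC(C)(C)[C@H]2CC1.O=C1C=C2CCCC(C)(C)[C@@H]2CC1 | intermediate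
10 | rac-(2S*,4aR*)-5,5-dimethyl-2,3,4,4a,5,6,7,8-octahydronaphthalen-2-ol (OH cis to H-4a) | O[C@@H]1C=C2CCCC(C)(C)[C@H]2CC1.O[C@H]1C=C2CCCC(C)(C)[C@@H]2CC1 | intermediate
11 | (2S,4aR)-5,5-dimethyl-2,3,4,4a,5,6,7,8-octahydronaphthalen-2-ol | O[C@@H]1C=C2CCCC(C)(C)[C@H]2CC1 | intermediate
12 | (2S,4aR)-5,5-dimethyldecahydro-1,8a-methanonaphthalen-2-ol, CH2 bridge on the face of OH and H-4a | O[C@@H]1[C@@H]2C[C@@]23CCCC(C)(C)[C@H]3CC1 | intermediate
13 | (4aR)-5,5-dimethyloctahydro-1,8a-methanonaphthalen-2(1H)-one, CH2 bridge cis to H-4a | O=C1[C@@H]2C[C@@]23CCCC(C)(C)[C@H]3CC1 | intermediate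
14 | lithium (4aR,8aS)-5,5,8a-trimethyl-3,4,4a,5,6,7,8,8a-octahydronaphthalen-2-olate (in situ) | CC1(C)CCC[C@@]2(C)[C@@H]1CCC(O[Li])=C2 | intermediate
15 | (1S,4aR,8aS)-1-{[2-bromo-3,6-bis(methoxymethoxy)phenyl](hydroxy)methyl}-5,5,8a-trimethyloctahydronaphthalen-2(1H)-one, both carbinol epimers | CC1(C)CCC[C@@]2(C)[C@@H]1CCC(=O)[C@@H]2C(O)c1c(Br)c(OCOC)ccc1OCOC | intermediate
16 | methanesulfonate of 15 (in situ) | CC1(C)CCC[C@@]2(C)[C@@H]1CCC(=O)[C@@H]2C(OS(C)(=O)=O)c1c(Br)c(OCOC)ccc1OCOC | intermediate
17 | (1Z,4aR,8aS)-1-[2-bromo-3,6-bis(methoxymethoxy)benzylidene]-5,5,8a-trimethyloctahydronaphthalen-2(1H)-one | CC1(C)CCC[C@@]2(C)[C@@H]1CCC(=O)/C2=C\c1c(Br)c(OCOC)ccc1OCOC | intermediate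
18 | (1Z,2R,4aR,8aS)-1-[2-bromo-3,6-bis(methoxymethoxy)benzylidene]-2,5,5,8a-tetramethyldecahydronaphthalen-2-ol | CC1(C)CCC[C@@]2(C)[C@@H]1CC[C@@](C)(O)/C2=C\c1c(Br)c(OCOC)ccc1OCOC | intermediate
19 | (1R,2R,4aR,8aS)-1-[2-bromo-3,6-bis(methoxymethoxy)benzyl]-2,5,5,8a-tetramethyldecahydronaphthalen-2-ol | CC1(C)CCC[C@@]2(C)[C@@H]1CC[C@@](C)(O)[C@@H]2Cc1c(Br)c(OCOC)ccc1OCOC | intermediate
20 | O,C-dilithio derivative of 19 (lithium alkoxide, aryllithium in place of Br; in situ) | CC1(C)CCC[C@@]2(C)[C@@H]1CC[C@@](C)(O[Li])[C@@H]2Cc1c([Li])c(OCOC)ccc1OCOC | intermediate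
21 | 2-{[(1R,2R,4aR,8aS)-2-hydroxy-2,5,5,8a-tetramethyldecahydronaphthalen-1-yl]methyl}-3,6-bis(methoxymethoxy)benzaldehyde | CC1(C)CCC[C@@]2(C)[C@@H]1CC[C@@](C)(O)[C@@H]2Cc1c(C=O)c(OCOC)ccc1OCOC | intermediate
22 | 3,6-dihydroxy-2-{[(1R,2R,4aR,8aS)-2-hydroxy-2,5,5,8a-tetramethyldecahydronaphthalen-1-yl]methyl}benzaldehyde (CNP0267523.2) | CC1(C)CCC[C@@]2(C)[C@@H]1CC[C@@](C)(O)[C@@H]2Cc1c(O)ccc(O)c1C=O | target

**Totals**
Total steps: 15. Longest linear sequence: 13 steps (steps 3–15, from 6-methoxy-1-tetralone 5); the aryl branch is 2 steps (steps 1–2) and joins at step 10.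

**Steps most likely to fail, with fallbacks**

Step 10 (one-flask reductive opening and aldol: lithium tert-butoxide and traces of NH3 accompany the enolate, and both partners are hindered). Fallback, from 13: the enolate is stored as an enol silane and the carbon–carbon bond is made under Lewis-acid activation of the aldehyde instead. The Li/NH3 opening is run as in step 10, NH3 is removed and Me3SiCl/Et3N (THF, −78 → 0 °C) is added. This gives the silyl enol ether trimethyl{[(4aR,8aS)-5,5,8a-trimethyl-3,4,4a,5,6,7,8,8a-octahydronaphthalen-2-yl]oxy}silane F1, which is purified by pentane extraction and short-path distillation. A Mukaiyama aldol addition of F1 to 4 (BF3·OEt2, CH2Cl2, −78 °C; aqueous NaHCO3) then returns to the route at 15.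

Step 12 (1,2-addition to a crowded, enolisable enone whose aryl group lies close to the carbonyl). Fallback, from 17: the one-carbon unit is added as a sulfur ylide. Dimethylsulfonium methylide (Me3S+ I−, KN(SiMe3)2, THF, −20 °C; Corey–Chaykovsky reaction) attacks the same β face and closes to the spiro-epoxide F2. LiEt3BH (THF, 0 °C) then opens F2 at its CH2 terminus and gives 18.

Step 13 (directed hydrogenation of a trisubstituted alkene flanked by two fully substituted carbons). Fallback, from 18: the hydrogen at C-9 is delivered through a silicon tether. The tertiary alcohol is silylated with chlorodimethylsilane (Et3N, DMAP, CH2Cl2) to the dimethylsilyl ether F3. Pt2[(CH2=CHSiMe2)2O]3 (1 mol %, toluene, 60 °C) then effects intramolecular hydrosilylation, adding Si–H cis across the alkene from the α face (Si to the benzylic carbon, H to C-9) to give the oxasilolane F4. n-Bu4NF in wet DMF at 60 °C cleaves the Si–O bond and protodesilylates the benzylic Si–C bond, arriving at 19.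

**Further compounds**
F1 | step 10 | trimethyl{[(4aR,8aS)-5,5,8a-trimethyl-3,4,4a,5,6,7,8,8a-octahydronaphthalen-2-yl]oxy}silane | CC1(C)CCC[C@@]2(C)[C@@H]1CCC(O[Si](C)(C)C)=C2
F2 | step 12 | spiro-epoxide of 17 at C-8 (O on the α face, CH2 on the β face), Z-benzylidene retained | CC1(C)CCC[C@@]2(C)[C@@H]1CC[C@]3(CO3)/C2=C\c4c(Br)c(OCOC)ccc4OCOC
F3 | step 13 | dimethylsilyl ether of 18 | CC1(C)CCC[C@@]2(C)[C@@H]1CC[C@@](C)(O[SiH](C)C)/C2=C\c1c(Br)c(OCOC)ccc1OCOC
F4 | step 13 | 2,2-dimethyl-1,2-oxasilolane fused at C-8/C-9 with the aryl group on the silicon-bearing carbon (H-9 α; configuration at the silylated carbon follows from cis addition and is lost on desilylation) | CC1(C)CCC[C@@]2(C)[C@@H]1CC[C@@]1(C)O[Si](C)(C)C(c3c(Br)c(OCOC)ccc3OCOC)[C@H]21
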